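**Retrosynthetic overview**
- C3–aryl bond, made last: the quaternary (S) centre comes from enantioselective Cu/bisoxazoline arylation of the arylidene-tetronic acid 7 with the aryl(mesityl)-λ3-iodane 12. The iodane reverses the polarity of the phenol para-carbon to an aryl cation equivalent, so two natively nucleophilic carbons are joined.
- C5=CH bond: Z-selective vinylogous aldol condensation of 3-prenyltetronic acid 6 with aldehyde 3.
- 6 from tetronic acid and prenol (Pd); 3 from 4-hydroxybenzaldehyde and prenyl bromide.
- 12 from 4-bromophenol: ortho-C-prenylation, silylation, Br→B, B→I(III).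
- Rings: none is built; the furanone ring is bought as tetronic acid and both benzene rings as phenols.

Prenyl = 3-methylbut-2-en-1-yl; TIPS = triisopropylsilyl; Mes = 2,4,6-trimethylphenyl.

The sense of induction in step 8 cannot be predicted for this new substrate class; both antipodes of the ligand are commercial and the first run settles the choice.

**Step 1**
Reactants: 1 4-hydroxybenzaldehyde; 2 prenyl bromide
Product: 3 4-hydroxy-3-prenylbenzaldehyde
Conditions: KOH (1.1 equiv), H2O, 2 (1.1 equiv), rt, 24 h
Reagents that add atoms: none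
Why: Phenoxide ortho-C-alkylation; in water the phenoxide oxygen is hydrogen-bonded, so the ring carbon ortho to O (para is blocked by CHO) attacks prenyl bromide at its CH2 end, with the O-prenyl ether as a separable by-product.

**Step 2**
Reactants: 4 tetronic acid; 5 prenol
Product: 6 4-hydroxy-3-prenylfuran-2(5H)-one (3-prenyltetronic acid)
Conditions: Pd(PPh3)4 (3 mol%), 4 (2.5 equiv), THF, 65 °C
Reagents that add atoms: none
Why: Tsuji–Trost C-allylation; the acidic tetronic acid (pKa about 3.8) activates prenol for ionisation by Pd(0), and the tetronate attacks the π-prenyl complex through C3 at the unhindered CH2 terminus to give the linear prenyl product, while excess 4 suppresses double prenylation.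

**Step 3**
Reactants: 6 3-prenyltetronic acid; 3 4-hydroxy-3-prenylbenzaldehyde
Product: 7 (Z)-4-hydroxy-5-[4-hydroxy-3-prenylbenzylidene]-3-prenylfuran-2(5H)-one
Conditions: DBU (3 equiv), MeCN, 65 °C; then 1 M HCl
Reagents that add atoms: none
Why: Vinylogous aldol condensation of the pulvinone type; C3 is blocked, so the tetronate reacts at C5 and E1cB loss of water gives the arylidene, the Z isomer (aryl syn to ring O) being the thermodynamic product under these reversible basic conditions.

**Step 4**
Reactants: 8 4-bromophenol; 2 prenyl bromide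
Product: 9 4-bromo-2-prenylphenol
Conditions: NaH (1.05 equiv), toluene, 0 °C to rt; 2 (1.0 equiv)
Reagents that add atoms: none
Why: ortho-C-prenylation of a sodium phenoxide as a tight ion pair in a non-polar solvent, which shields oxygen and directs the prenyl group to the free ortho carbon (para is blocked by Br).

**Step 5**
Reactants: 9 4-bromo-2-prenylphenol
Product: 10 (4-bromo-2-prenylphenoxy)triisopropylsilane
Conditions: TIPSCl, imidazole, DMF, rt
Reagents that add atoms: triisopropylsilyl chloride CC(C)[Si](Cl)(C(C)C)C(C)C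
Why: Standard phenol silylation; the TIPS ether tolerates n-BuLi, BF3 and the iodane chemistry and is later removed by fluoride without touching the prenyl groups or the lactone.

**Step 6**
Reactants: 10 (4-bromo-2-prenylphenoxy)triisopropylsilane
Product: 11 [3-prenyl-4-(triisopropylsilyloxy)phenyl]boronic acid
Conditions: n-BuLi, THF, −78 °C; B(OiPr)3, −78 °C to rt; 1 M HCl, 0 °C, brief
Reagents that add atoms: triisopropyl borate CC(C)OB(OC(C)C)OC(C)C; water O
Why: Bromine–lithium exchange, trapping of the aryllithium as the borate and mild hydrolysis; the exchange is much faster than any allylic/benzylic deprotonation at −78 °C.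

**Step 7**
Reactants: 11 [3-prenyl-4-(triisopropylsilyloxy)phenyl]boronic acid
Product: 12 [3-prenyl-4-(triisopropylsilyloxy)phenyl](mesityl)iodonium tetrafluoroborate
Conditions: MesI(OAc)2, BF3·OEt2, CH2Cl2, 0 °C, 30 min; then sat. aq. NaBF4
Reagents that add atoms: iodomesitylene diacetate CC(=O)OI(OC(C)=O)c1c(C)cc(C)cc1C; sodium tetrafluoroborate [Na+].F[B-](F)(F)F
Why: Regiospecific boron-to-iodine(III) ipso transmetallation of an arylboronic acid with a BF3-activated (diacetoxyiodo)arene, fast at 0 °C so the prenyl alkene and silyl ether are not exposed for long; mesityl serves as the non-transferred ligand.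

**Step 8**
Reactants: 7 (Z)-4-hydroxy-5-[4-hydroxy-3-prenylbenzylidene]-3-prenylfuran-2(5H)-one; 12 aryl(mesityl)iodonium tetrafluoroborate
Product: 14 (3S,5Z)-5-[4-hydroxy-3-prenylbenzylidene]-3-(4-hydroxy-3-prenylphenyl)-3-prenylfuran-2,4(3H,5H)-dione (target CNP0567773.1), via triisopropylsilyl ether 13 (not isolated)
Conditions: (CuOTf)2·PhMe (5 mol%), Ph-BOX (12 mol%, enantiomer chosen for the 3S configuration), NaHCO3 (1.2 equiv), 12 (1.2 equiv), CH2Cl2, −20 °C; then TBAF/AcOH (1:1), THF, 0 °C
Reagents that add atoms: none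
Why: Proposed new method: Cu(I)/bisoxazoline adds oxidatively to the iodane to give a chiral aryl–Cu(III) electrophile (an aryl cation equivalent from the normally nucleophilic phenol para-carbon, the bulky mesityl staying on iodine), the tetronate (the only site deprotonated by bicarbonate, the phenol staying neutral) binds through oxygen and C3–aryl reductive elimination creates the quaternary centre, the ligand choosing the enolate face that is differentiated by the large 5-arylidene flank versus the ring-oxygen flank to give (S); the closest known reactions are Cu/bisoxazoline enantioselective arylations of enol silanes and of indole C3 (quaternary centres) with diaryliodonium salts and the racemic C-arylation of 2-substituted cyclic 1,3-dicarbonyls by diaryliodonium salts; buffered fluoride then cleaves the aryl silyl ether in the same flask.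

**Compound list**
1 | 4-hydroxybenzaldehyde | O=Cc1ccc(O)cc1 | starting material
2 | prenyl bromide (1-bromo-3-methylbut-2-ene) | CC(C)=CCBr | starting material
3 | 4-hydroxy-3-(3-methylbut-2-en-1-yl)benzaldehyde | CC(C)=CCc1cc(C=O)ccc1O | intermediate
4 | tetronic acid (4-hydroxyfuran-2(5H)-one) | OC1=CC(=O)OC1 | starting material
5 | prenol (3-methylbut-2-en-1-ol) | CC(C)=CCO | starting material
6 | 4-hydroxy-3-(3-methylbut-2-en-1-yl)furan-2(5H)-one | CC(C)=CCC1=C(O)COC1=O | intermediate
7 | (Z)-4-hydroxy-5-[4-hydroxy-3-prenylbenzylidene]-3-prenylfuran-2(5H)-one | CC(C)=CCc1cc(/C=C2\OC(=O)C(CC=C(C)C)=C2O)ccc1O | intermediate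
8 | 4-bromophenol | Oc1ccc(Br)cc1 | starting material
9 | 4-bromo-2-(3-methylbut-2-en-1-yl)phenol | CC(C)=CCc1cc(Br)ccc1O | intermediate
10 | (4-bromo-2-prenylphenoxy)triisopropylsilane | CC(C)=CCc1cc(Br)ccc1O[Si](C(C)C)(C(C)C)C(C)C | intermediate
11 | [3-prenyl-4-(triisopropylsilyloxy)phenyl]boronic acid | CC(C)=CCc1cc(B(O)O)ccc1O[Si](C(C)C)(C(C)C)C(C)C | intermediate
12 | [3-prenyl-4-(triisopropylsilyloxy)phenyl](2,4,6-trimethylphenyl)iodonium tetrafluoroborate | CC(C)=CCc1cc([I+]c2c(C)cc(C)cc2C)ccc1O[Si](C(C)C)(C(C)C)C(C)C.F[B-](F)(F)F | intermediate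
13 | (3S,5Z)-5-[4-hydroxy-3-prenylbenzylidene]-3-prenyl-3-[3-prenyl-4-(triisopropylsilyloxy)phenyl]furan-2,4(3H,5H)-dione | CC(C)=CCc1cc(/C=C2\OC(=O)[C@@](CC=C(C)C)(c3ccc(O[Si](C(C)C)(C(C)C)C(C)C)c(CC=C(C)C)c3)C2=O)ccc1O | intermediate
14 | (3S,5Z)-5-[4-hydroxy-3-prenylbenzylidene]-3-(4-hydroxy-3-prenylphenyl)-3-prenylfuran-2,4(3H,5H)-dione | CC(C)=CCc1cc(/C=C2\OC(=O)[C@@](CC=C(C)C)(c3ccc(O)c(CC=C(C)C)c3)C2=O)ccc1O | target

**Totals**
Total step count: 8. Longest linear sequence: 5 steps (8 → 9 → 10 → 11 → 12 → 14, steps 4–8).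

**Three steps most likely to fail**

Step 8 (enantioselective C3-arylation; risks are low ee and O-arylation of the tetronate or phenol). The fallback sets out from 7 together with 12. The arylation is run with an achiral copper catalyst (Cu(OTf)2, 2,6-di-tert-butylpyridine, CH2Cl2, rt) to give the racemic (5Z)-triisopropylsilyl ether F1. This is resolved by preparative SFC on a chiral stationary phase, and the unwanted (3R,5Z)-triisopropylsilyl ether F2 is set aside. The fallback comes back to the route at 13, which is desilylated with TBAF/AcOH as in step 8. The stereocentre then comes from resolution instead of catalysis.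

Step 3 (the free-phenol aldehyde may be too poor an electrophile for the tetronate under DBU). The fallback sets out from 6 and reverses the order of the two bond formations. 6 is arylated with 12 under the copper/bisoxazoline conditions of step 8, with the ligand enantiomer selected to give (S)-3-prenyl-3-[3-prenyl-4-(triisopropylsilyloxy)phenyl]furan-2,4(3H,5H)-dione F3. Its C5 methylene, now part of a neutral dione flanked by a ketone and the ring oxygen, condenses with 3 under aurone-type Knoevenagel conditions (neutral alumina, CH2Cl2, rt, or piperidinium acetate, toluene, 60 °C). This gives 13, where the fallback comes back to the route before desilylation.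

Step 7 (the prenyl alkene may not survive the iodine(III)/BF3 medium). The fallback sets out from 8 and carries the side chain as an allyl group through the iodane chemistry.
- O-allylation (allyl bromide, K2CO3, acetone) gives allyl 4-bromophenyl ether F4.
- Aromatic Claisen rearrangement (PhNEt2, 200 °C) gives 2-allyl-4-bromophenol F5.
- Silylation gives (2-allyl-4-bromophenoxy)triisopropylsilane F6.
- Lithiation–borylation gives [3-allyl-4-(triisopropylsilyloxy)phenyl]boronic acid F7.
- Boron–iodine(III) exchange as in step 7 gives [3-allyl-4-(triisopropylsilyloxy)phenyl](mesityl)iodonium tetrafluoroborate F8.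
- Copper/bisoxazoline arylation of 7 (ligand of the appropriate hand) gives the (3S,5Z) allyl analogue of the silyl ether F9.
- Cross-metathesis with 2-methylbut-2-ene (Hoveyda–Grubbs II, CH2Cl2, 40 °C) converts the terminal allyl into prenyl and leaves the trisubstituted alkenes alone.

The fallback comes back to the route at 13.

**Further compounds**
F1 | step 8 | racemic (5Z)-5-[4-hydroxy-3-prenylbenzylidene]-3-prenyl-3-[3-prenyl-4-(triisopropylsilyloxy)phenyl]furan-2,4(3H,5H)-dione | CC(C)=CCc1cc(/C=C2\OC(=O)C(CC=C(C)C)(c3ccc(O[Si](C(C)C)(C(C)C)C(C)C)c(CC=C(C)C)c3)C2=O)ccc1O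
F2 | step 8 | (3R,5Z)-5-[4-hydroxy-3-prenylbenzylidene]-3-prenyl-3-[3-prenyl-4-(triisopropylsilyloxy)phenyl]furan-2,4(3H,5H)-dione | CC(C)=CCc1cc(/C=C2\OC(=O)[C@](CC=C(C)C)(c3ccc(O[Si](C(C)C)(C(C)C)C(C)C)c(CC=C(C)C)c3)C2=O)ccc1O
F3 | step 3 | (S)-3-prenyl-3-[3-prenyl-4-(triisopropylsilyloxy)phenyl]furan-2,4(3H,5H)-dione | C1OC(=O)[C@@](CC=C(C)C)(c2ccc(O[Si](C(C)C)(C(C)C)C(C)C)c(CC=C(C)C)c2)C1=O
F4 | step 7 | allyl 4-bromophenyl ether | C=CCOc1ccc(Br)cc1
F5 | step 7 | 2-allyl-4-bromophenol | C=CCc1cc(Br)ccc1O
F6 | step 7 | (2-allyl-4-bromophenoxy)triisopropylsilane | C=CCc1cc(Br)ccc1O[Si](C(C)C)(C(C)C)C(C)C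
F7 | step 7 | [3-allyl-4-(triisopropylsilyloxy)phenyl]boronic acid | C=CCc1cc(B(O)O)ccc1O[Si](C(C)C)(C(C)C)C(C)C
F8 | step 7 | [3-allyl-4-(triisopropylsilyloxy)phenyl](2,4,6-trimethylphenyl)iodonium tetrafluoroborate | C=CCc1cc([I+]c2c(C)cc(C)cc2C)ccc1O[Si](C(C)C)(C(C)C)C(C)C.F[B-](F)(F)F
F9 | step 7 | (3S,5Z)-3-[3-allyl-4-(triisopropylsilyloxy)phenyl]-5-[4-hydroxy-3-prenylbenzylidene]-3-prenylfuran-2,4(3H,5H)-dione | CC(C)=CCc1cc(/C=C2\OC(=O)[C@@](CC=C(C)C)(c3ccc(O[Si](C(C)C)(C(C)C)C(C)C)c(CC=C)c3)C2=O)ccc1O
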